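**Retrosynthetic overview**

- The strategy rests on ring C (O1–C2–C3–C4–C4a–C8a). C3 lies between the enol-ether carbon C2 and the carbonyl carbon C4, so deleting C3 leaves the five-membered O1–C2–C4(=O)–C4a–C8a ring of a benzofuran-3(2H)-one.
- C3 is therefore inserted as CBr2 into the C=C bond of the derived 3-siloxybenzofuran, forming C2–C3 and C3–C4. The bromine that stays on C3 is the handle for a Negishi coupling that brings in the 4-methoxybenzyl group (ring B).
- The C8 formyl group comes last, by a Duff reaction ortho to the freed 7-OH at the only open carbon of ring A.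
- The benzofuranone comes from 3-methoxy-2-methylphenol by O-TIPS protection, meta C–H borylation/oxidation (third oxygen), lithiation between OMOM and OMe (TIPS screens the other site), chloroacetylation and phenoxide closure.
- Ring order: ring A is bought, the five-membered oxygen ring is closed in step 5 and expanded to ring C in step 7, and ring B is attached in step 9.

Key step: step 7

Remark: the target has no stereocentre and no configured double bond. The only stereocentres on the way are the two ring-fusion carbons of the transient cyclopropane, and they are lost in the same step. The C7 oxygen is carried as its TIPS ether from step 1 to step 10.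

**Step 1**
Reactants: 1 3-methoxy-2-methylphenol
Product: 2 triisopropyl(3-methoxy-2-methylphenoxy)silane
Conditions: TIPSCl (1.2 equiv), imidazole (2.5 equiv), DMF, 25–40 °C
Reagents that add atoms: chlorotriisopropylsilane (TIPSCl), CC(C)[Si](Cl)(C(C)C)C(C)C
Why: Imidazole-promoted O-silylation of a phenol is routine, and the bulky TIPS ether is chosen because it resists n-BuLi, dilute acid and hindered alkoxide and later screens its own ortho C–H from lithiation.

**Step 2**
Reactants: 2 triisopropyl(3-methoxy-2-methylphenoxy)silane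
Product: 4 3-methoxy-4-methyl-5-[(triisopropylsilyl)oxy]phenol, via aryl pinacol boronate 3 (not isolated)
Conditions: B2pin2 (1.0 equiv), [Ir(OMe)(cod)]2 (1.5 mol %), 4,4'-di-tert-butyl-2,2'-bipyridine (3 mol %), THF, 80 °C; evaporate; KHSO5 (as Oxone, 2KHSO5·KHSO4·K2SO4, 1.1 equiv), acetone–H2O, 0 → 25 °C
Reagents that add atoms: bis(pinacolato)diboron, CC1(C)OB(OC1(C)C)B1OC(C)(C)C(C)(C)O1 (boryl group of 3); potassium peroxymonosulfate, [K+].[O-]S(=O)(=O)OO (phenol oxygen of 4)
Why: Iridium-catalysed aromatic C–H borylation is sterically governed and should take the only C–H without an ortho substituent (meta to both oxygens, para to the methyl group), and the one-pot peroxymonosulfate oxidation replaces boron by oxygen at the same carbon through a 1,2-aryl shift.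

**Step 3**
Reactants: 4 3-methoxy-4-methyl-5-[(triisopropylsilyl)oxy]phenol
Product: 5 triisopropyl[3-methoxy-5-(methoxymethoxy)-2-methylphenoxy]silane
Conditions: MOMCl (1.5 equiv), iPr2NEt (2 equiv), CH2Cl2, 0 → 25 °C
Reagents that add atoms: chloromethyl methyl ether (MOMCl), COCCl
Why: Base-mediated O-alkylation of the free phenol gives the acetal, which is a strong directing group for step 4 and can be removed with mild acid beside the aryl TIPS ether.

**Step 4**
Reactants: 5 triisopropyl[3-methoxy-5-(methoxymethoxy)-2-methylphenoxy]silane; 6 2-chloro-N-methoxy-N-methylacetamide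
Product: 8 2-chloro-1-{2-methoxy-6-(methoxymethoxy)-3-methyl-4-[(triisopropylsilyl)oxy]phenyl}ethan-1-one, via aryllithium 7 (not isolated)
Conditions: n-BuLi (1.1 equiv), THF, 0 °C, 1 h; then 6 (1.3 equiv), −78 °C, 2 h; AcOH (1.5 equiv), −78 °C
Reagents that add atoms: n-butyllithium, [Li]CCCC (lithium of 7 only)
Why: Directed ortho-metalation followed by a Weinreb ketone synthesis: the C–H between OMOM and OMe is activated by both oxygens while the other MOM-ortho C–H is screened by TIPS, and the chelated tetrahedral adduct of the N-methoxy-N-methylamide holds until the cold acid quench, so neither over-addition nor epoxide formation should intervene.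

**Step 5**
Reactants: 8 2-chloro-1-{2-methoxy-6-(methoxymethoxy)-3-methyl-4-[(triisopropylsilyl)oxy]phenyl}ethan-1-one
Product: 10 4-methoxy-5-methyl-6-[(triisopropylsilyl)oxy]benzofuran-3(2H)-one, via free phenol chloroketone 9 (not isolated)
Conditions: HCl (cat.), MeOH, 40 °C; evaporate; K2CO3 (1.5 equiv), MeCN, 25 °C, Ar
Reagents that add atoms: none
Why: Acid-catalysed acetal exchange with methanol frees the phenol next to the ketone (aryl TIPS ethers tolerate this), and its phenoxide displaces the primary α-keto chloride in a 5-exo-tet intramolecular Williamson reaction, the classical coumaranone closure.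

**Step 6**
Reactants: 10 4-methoxy-5-methyl-6-[(triisopropylsilyl)oxy]benzofuran-3(2H)-one
Product: 11 tert-butyl({4-methoxy-5-methyl-6-[(triisopropylsilyl)oxy]benzofuran-3-yl}oxy)dimethylsilane
Conditions: TBSOTf (1.2 equiv), Et3N (2 equiv), CH2Cl2, 0 °C
Reagents that add atoms: tert-butyldimethylsilyl triflate (TBSOTf), CC(C)(C)[Si](C)(C)OS(=O)(=O)C(F)(F)F
Why: Soft enolisation with a silyl triflate and an amine should give O-silylation only, driven by the aromaticity of the benzofuran that is formed.

**Step 7**
Reactants: 11 tert-butyl({4-methoxy-5-methyl-6-[(triisopropylsilyl)oxy]benzofuran-3-yl}oxy)dimethylsilane; 12 bromoform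
Product: 15 3-bromo-5-methoxy-6-methyl-7-[(triisopropylsilyl)oxy]-4H-chromen-4-one, via dibromocyclopropane 13 (not isolated), via siloxybenzopyrylium bromide 14 (not isolated)
Conditions: 12 (2.5 equiv), KOC(CH3)3 (3 equiv, solid, in portions), pentane, −30 → 25 °C; aq. NH4Cl
Reagents that add atoms: none
Why: Proposed new method: KOC(CH3)3 deprotonates CHBr3, α-elimination of bromide gives singlet CBr2, and this electrophilic carbene should add in a concerted [2+1] manner to the furan C2=C3 bond of 11 to give the cis-fused dibromocyclopropane 13. The bromide endo to the five-membered ring should then leave together with disrotatory 2π-electrocyclic opening of the shared C–C bond, so ring C is closed not by cyclisation but by one-carbon expansion of the furan ring, with the carbene carbon bonded to the old C2 (chromone C2–C3) and to the old siloxy carbon (chromone C3–C4) and still carrying one bromine. The cation formed, 3-bromo-4-siloxybenzopyrylium 14, is stabilised by O1 and by the siloxy oxygen, and loss of its silyl group to bromide, tert-butoxide or water at work-up gives the 4-pyranone 15. The closest known reactions are the dihalocarbene ring expansion of cyclic silyl enol ethers to 2-halo enones one carbon larger and the Ciamician–Dennstedt expansion of pyrroles and indoles to 3-halopyridines and 3-haloquinolines, and 3-siloxybenzofurans have not been used in either. The two stereocentres of 13 are cis by ring fusion and both vanish on opening, so no stereocontrol is needed. The step needs carbene attack at the furan C=C rather than at ring A, secured by its double donor substitution (O1 on one carbon, OSi on the other), and survival of the Si–O bonds until carbene transfer, secured by adding the base slowly to excess bromoform in cold pentane and by the bulk of the TBS and TIPS groups.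

**Step 8**
Reactants: 16 4-methoxybenzyl chloride
Product: 17 (4-methoxybenzyl)zinc chloride (titrated THF solution, LiCl-complexed)
Conditions: Zn dust (1.5 equiv), LiCl (1.5 equiv), THF, 0 → 25 °C
Reagents that add atoms: zinc, [Zn]
Why: LiCl-assisted direct insertion of zinc dust into a benzylic C–Cl bond is a standard preparation of benzylic zinc chlorides, and the cold start keeps Wurtz-type homocoupling down.

**Step 9**
Reactants: 15 3-bromo-5-methoxy-6-methyl-7-[(triisopropylsilyl)oxy]-4H-chromen-4-one; 17 (4-methoxybenzyl)zinc chloride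
Product: 18 5-methoxy-3-(4-methoxybenzyl)-6-methyl-7-[(triisopropylsilyl)oxy]-4H-chromen-4-one
Conditions: 17 (1.5 equiv), Pd(PPh3)4 (5 mol %), THF, 50 °C
Reagents that add atoms: none
Why: Negishi coupling: zerovalent palladium inserts readily into the C3–Br bond of the α-bromo enone unit, and the benzylic zinc reagent transmetalates fast, has no β-hydrogen and is too mild to add to C2 or C4 of the chromone.

**Step 10**
Reactants: 18 5-methoxy-3-(4-methoxybenzyl)-6-methyl-7-[(triisopropylsilyl)oxy]-4H-chromen-4-one
Product: 19 7-hydroxy-5-methoxy-3-(4-methoxybenzyl)-6-methyl-4H-chromen-4-one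
Conditions: Bu4NF (1.1 equiv), AcOH (1.1 equiv), THF, 0 °C
Reagents that add atoms: none
Why: Fluoride cleaves the aryl silyl ether, driven by the Si–F bond, and acetic acid buffers the phenoxide so that the base-sensitive pyranone ring is not opened.

**Step 11**
Reactants: 19 7-hydroxy-5-methoxy-3-(4-methoxybenzyl)-6-methyl-4H-chromen-4-one
Product: 20 7-hydroxy-5-methoxy-3-(4-methoxybenzyl)-6-methyl-4-oxo-4H-chromene-8-carbaldehyde (target)
Conditions: hexamethylenetetramine (4 equiv), AcOH, 100 °C; then 3 M aq. HCl, 80 °C
Reagents that add atoms: hexamethylenetetramine, C1N2CN3CN1CN(C2)C3 (formyl carbon); water, O (formyl oxygen)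
Why: Duff reaction: the iminium ion from protonated hexamethylenetetramine attacks ortho to the free phenol at C8, the only unsubstituted carbon of ring A and one activated by 7-OH, O1 and 5-OMe, then hydride transfer and acid hydrolysis give the aldehyde, while the plain anisole ring B should not react in acetic acid.

**Compound list**

1 | 3-methoxy-2-methylphenol | COc1cccc(O)c1C | starting material
2 | triisopropyl(3-methoxy-2-methylphenoxy)silane | COc1cccc(O[Si](C(C)C)(C(C)C)C(C)C)c1C | intermediate
3 | 2-{3-methoxy-4-methyl-5-[(triisopropylsilyl)oxy]phenyl}-4,4,5,5-tetramethyl-1,3,2-dioxaborolane | COc1cc(B2OC(C)(C)C(C)(C)O2)cc(O[Si](C(C)C)(C(C)C)C(C)C)c1C | intermediate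
4 | 3-methoxy-4-methyl-5-[(triisopropylsilyl)oxy]phenol | COc1cc(O)cc(O[Si](C(C)C)(C(C)C)C(C)C)c1C | intermediate
5 | triisopropyl[3-methoxy-5-(methoxymethoxy)-2-methylphenoxy]silane | COCOc1cc(OC)c(C)c(O[Si](C(C)C)(C(C)C)C(C)C)c1 | intermediate
6 | 2-chloro-N-methoxy-N-methylacetamide | CON(C)C(=O)CCl | starting material
7 | {2-methoxy-6-(methoxymethoxy)-3-methyl-4-[(triisopropylsilyl)oxy]phenyl}lithium | [Li]c1c(OC)c(C)c(O[Si](C(C)C)(C(C)C)C(C)C)cc1OCOC | intermediate
8 | 2-chloro-1-{2-methoxy-6-(methoxymethoxy)-3-methyl-4-[(triisopropylsilyl)oxy]phenyl}ethan-1-one | COCOc1cc(O[Si](C(C)C)(C(C)C)C(C)C)c(C)c(OC)c1C(=O)CCl | intermediate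
9 | 2-chloro-1-{6-hydroxy-2-methoxy-3-methyl-4-[(triisopropylsilyl)oxy]phenyl}ethan-1-one | COc1c(C)c(O[Si](C(C)C)(C(C)C)C(C)C)cc(O)c1C(=O)CCl | intermediate
10 | 4-methoxy-5-methyl-6-[(triisopropylsilyl)oxy]benzofuran-3(2H)-one | COc1c(C)c(O[Si](C(C)C)(C(C)C)C(C)C)cc2OCC(=O)c12 | intermediate
11 | tert-butyl({4-methoxy-5-methyl-6-[(triisopropylsilyl)oxy]benzofuran-3-yl}oxy)dimethylsilane | COc1c(C)c(O[Si](C(C)C)(C(C)C)C(C)C)cc2occ(O[Si](C)(C)C(C)(C)C)c12 | intermediate
12 | bromoform | BrC(Br)Br | starting material
13 | 1,1-dibromo-6b-[(tert-butyldimethylsilyl)oxy]-6-methoxy-5-methyl-4-[(triisopropylsilyl)oxy]-1a,6b-dihydro-1H-cyclopropa[b]benzofuran (racemic, cis ring fusion; one enantiomer drawn) | CC(C)(C)[Si](C)(C)O[C@@]12c3c(OC)c(C)c(O[Si](C(C)C)(C(C)C)C(C)C)cc3O[C@@H]1C2(Br)Br | intermediate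
14 | 3-bromo-4-[(tert-butyldimethylsilyl)oxy]-5-methoxy-6-methyl-7-[(triisopropylsilyl)oxy]chromenylium bromide | COc1c(C)c(O[Si](C(C)C)(C(C)C)C(C)C)cc2[o+]cc(Br)c(O[Si](C)(C)C(C)(C)C)c12.[Br-] | intermediate
15 | 3-bromo-5-methoxy-6-methyl-7-[(triisopropylsilyl)oxy]-4H-chromen-4-one | COc1c(C)c(O[Si](C(C)C)(C(C)C)C(C)C)cc2occ(Br)c(=O)c12 | intermediate
16 | 4-methoxybenzyl chloride | COc1ccc(CCl)cc1 | starting material
17 | (4-methoxybenzyl)zinc chloride | COc1ccc(C[Zn]Cl)cc1 | intermediate
18 | 5-methoxy-3-(4-methoxybenzyl)-6-methyl-7-[(triisopropylsilyl)oxy]-4H-chromen-4-one | COc1ccc(Cc2coc3cc(O[Si](C(C)C)(C(C)C)C(C)C)c(C)c(OC)c3c2=O)cc1 | intermediate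
19 | 7-hydroxy-5-methoxy-3-(4-methoxybenzyl)-6-methyl-4H-chromen-4-one | COc1ccc(Cc2coc3cc(O)c(C)c(OC)c3c2=O)cc1 | intermediate
20 | 7-hydroxy-5-methoxy-3-(4-methoxybenzyl)-6-methyl-4-oxo-4H-chromene-8-carbaldehyde | COc1ccc(Cc2coc3c(C=O)c(O)c(C)c(OC)c3c2=O)cc1 | target

**Totals**

Total step count: 11.
Longest linear sequence: 10 (steps 1–7, 9, 10 and 11; step 8 is a one-step side branch).

**Three steps most likely to fail**

1. Step 7 (bears the label).
   - What may go wrong: tert-butoxide may strip the enol silyl group before carbene transfer. Excess base may add to C2 of the new pyranone and open ring C. Carbene transfer to the crowded, peri-substituted enol ether may be slow.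
   - Fallback: known chemistry without a carbene, setting out from 5 and coming back at 15.
   - Lithiation of 5 as in step 4 (through 7) and quenching with N-methoxy-N-methylacetamide should give 1-{2-methoxy-6-(methoxymethoxy)-3-methyl-4-[(triisopropylsilyl)oxy]phenyl}ethan-1-one F1.
   - Catalytic HCl in methanol should free the phenol to give 1-{6-hydroxy-2-methoxy-3-methyl-4-[(triisopropylsilyl)oxy]phenyl}ethan-1-one F2.
   - Heating with N,N-dimethylformamide dimethyl acetal in toluene should give (E)-3-(dimethylamino)-1-{6-hydroxy-2-methoxy-3-methyl-4-[(triisopropylsilyl)oxy]phenyl}prop-2-en-1-one F3.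
   - Bromine (1 equiv) in CHCl3 at 0 °C should brominate the α-carbon of the enaminone. The phenol should then close onto the iminium carbon with loss of dimethylamine, the established enaminone halocyclisation to 3-halochromones, giving 15.

2. Step 11.
   - What may go wrong: electrophilic substitution may be sluggish on a ring A that is deactivated by the pyranone carbonyl. The reaction may stall at the benzylamine stage. Aminomethylation may compete ortho to the methoxy group of ring B.
   - Fallback: halogenation, cross-coupling and oxidative cleavage in place of electrophilic formylation, setting out from 19 and coming back at 20.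
   - N-Iodosuccinimide in DMF at 0 °C should iodinate the only free, phenol-activated carbon to give 7-hydroxy-8-iodo-5-methoxy-3-(4-methoxybenzyl)-6-methyl-4H-chromen-4-one F4.
   - Suzuki–Miyaura coupling with potassium vinyltrifluoroborate (PdCl2(dppf), K2CO3, THF–H2O, 70 °C) should give 8-ethenyl-7-hydroxy-5-methoxy-3-(4-methoxybenzyl)-6-methyl-4H-chromen-4-one F5.
   - Lemieux–Johnson oxidation (OsO4 cat., NaIO4, 2,6-lutidine, dioxane–H2O) should cleave the electron-rich styrene double bond in preference to the electron-poor C2=C3 bond, giving 20.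

3. Step 4.
   - What may go wrong: proton transfer from the acidic α-chloro amide to the hindered aryllithium may occur in place of addition. Site selectivity may erode during lithiation. The tetrahedral adduct may collapse early.
   - Fallback: carboxylation and diazoketone homologation in place of direct chloroacetylation, setting out from 5 and coming back at 10.
   - Aryllithium 7 is quenched with CO2, a small electrophile that cannot enolise, to give 2-methoxy-6-(methoxymethoxy)-3-methyl-4-[(triisopropylsilyl)oxy]benzoic acid F6.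
   - 1-Chloro-N,N,2-trimethylprop-1-en-1-amine in CH2Cl2 (neutral conditions that spare the MOM group) should give 2-methoxy-6-(methoxymethoxy)-3-methyl-4-[(triisopropylsilyl)oxy]benzoyl chloride F7.
   - Excess diazomethane in Et2O at 0 °C should give 2-diazo-1-{2-methoxy-6-(methoxymethoxy)-3-methyl-4-[(triisopropylsilyl)oxy]phenyl}ethan-1-one F8.
   - HCl in MeOH–Et2O should replace N2 by chloride (Nierenstein-type reaction) and remove the MOM group to give 9. This is closed with K2CO3 in MeCN as in step 5 to give 10.

**Further compounds**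

F1 | step 7 | 1-{2-methoxy-6-(methoxymethoxy)-3-methyl-4-[(triisopropylsilyl)oxy]phenyl}ethan-1-one | COCOc1cc(O[Si](C(C)C)(C(C)C)C(C)C)c(C)c(OC)c1C(C)=O
F2 | step 7 | 1-{6-hydroxy-2-methoxy-3-methyl-4-[(triisopropylsilyl)oxy]phenyl}ethan-1-one | COc1c(C)c(O[Si](C(C)C)(C(C)C)C(C)C)cc(O)c1C(C)=O
F3 | step 7 | (E)-3-(dimethylamino)-1-{6-hydroxy-2-methoxy-3-methyl-4-[(triisopropylsilyl)oxy]phenyl}prop-2-en-1-one | COc1c(C)c(O[Si](C(C)C)(C(C)C)C(C)C)cc(O)c1C(=O)/C=C/N(C)C
F4 | step 11 | 7-hydroxy-8-iodo-5-methoxy-3-(4-methoxybenzyl)-6-methyl-4H-chromen-4-one | COc1ccc(Cc2coc3c(I)c(O)c(C)c(OC)c3c2=O)cc1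
F5 | step 11 | 8-ethenyl-7-hydroxy-5-methoxy-3-(4-methoxybenzyl)-6-methyl-4H-chromen-4-one | COc1ccc(Cc2coc3c(C=C)c(O)c(C)c(OC)c3c2=O)cc1
F6 | step 4 | 2-methoxy-6-(methoxymethoxy)-3-methyl-4-[(triisopropylsilyl)oxy]benzoic acid | COCOc1cc(O[Si](C(C)C)(C(C)C)C(C)C)c(C)c(OC)c1C(=O)O
F7 | step 4 | 2-methoxy-6-(methoxymethoxy)-3-methyl-4-[(triisopropylsilyl)oxy]benzoyl chloride | COCOc1cc(O[Si](C(C)C)(C(C)C)C(C)C)c(C)c(OC)c1C(=O)Cl
F8 | step 4 | 2-diazo-1-{2-methoxy-6-(methoxymethoxy)-3-methyl-4-[(triisopropylsilyl)oxy]phenyl}ethan-1-one | COCOc1cc(O[Si](C(C)C)(C(C)C)C(C)C)c(C)c(OC)c1C(=O)C=[N+]=[N-]
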